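## Retrosynthetic overview

1. The target is a 7-endo bicyclo[3.3.1]nonane-2,4,9-trione; the last disconnection removes two tosyl groups from the catechol.
2. Key disconnection is C5–C6, closing ring A last. C5, normally the nucleophilic enol carbon, is used with reversed polarity as an enolonium equivalent (tertiary α-bromo-β-dicarbonyl, then its electrophilic radical) against the nucleophilic alkene terminus C6. The same step sets C5 and C7.
3. The quaternary–quaternary C1–C8 bond comes from a [3,3] shift of a para-O-allyl ether of the aromatic acylphloroglucinol, with a chiral ammonium counter-ion choosing C1 over C5.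
4. Ring B is the phloroglucinol ring itself: Friedel–Crafts acylation, two C-prenylations, Mitsunobu etherification, then dearomatisation in the [3,3] step.
5. The side-chain allylic alcohol comes from ethyl but-2-ynoate, Me2CuLi and geranyl bromide. Ring order: B (aromatic, then dearomatised) → A.

Assumption: ring carbons are labelled C1–C9 as in the bicyclo[3.3.1]nonane of the target throughout, and one calibration run settles which alkaloid gives the (S)-dienone in step 7.

## Route

Step 1
Reactants: 1 ethyl but-2-ynoate; 2 geranyl bromide, (2E)-1-bromo-3,7-dimethylocta-2,6-diene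
Product: 4 ethyl (4E)-5,9-dimethyl-2-(propan-2-ylidene)deca-4,8-dienoate, via alkenylcuprate 3 (not isolated)
Conditions: MeLi (2 equiv), CuI, THF, 0 °C; 1, −78 °C; then 2, DMPU, −78 → −20 °C
Reagents that add atoms: lithium dimethylcuprate, [Li+].C[Cu-]C
Why: Carbocupration of the ynoate gives the α-cuprio acrylate, which is allylated at carbon on the primary terminus of the γ,γ-disubstituted bromide (conjugate addition then enolate-type trapping); the new alkene carries two methyl groups so no geometry arises, and the E alkene of 2 is untouched.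

Step 2
Reactants: 4 ethyl (4E)-5,9-dimethyl-2-(propan-2-ylidene)deca-4,8-dienoate
Product: 5 (4E)-5,9-dimethyl-2-(propan-2-ylidene)deca-4,8-dien-1-ol
Conditions: iBu2AlH (2.5 equiv), CH2Cl2, −78 → 0 °C
Reagents that add atoms: none
Why: 1,2-Reduction of the hindered tetrasubstituted enoate by iBu2AlH gives the allylic alcohol without touching the isolated alkenes.

Step 3
Reactants: 6 3,4-dihydroxybenzoic acid; 7 4-methylbenzenesulfonyl chloride (TsCl, 2.5 equiv, one equivalent consumed per phenol)
Product: 8 3,4-bis(tosyloxy)benzoic acid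
Conditions: TsCl (2.5 equiv, added in portions), NaOH, H2O/THF, 0 °C → rt (N2); then HCl
Reagents that add atoms: 4-methylbenzenesulfonyl chloride (the second equivalent of 7), Cc1ccc(cc1)S(Cl)(=O)=O
Why: Schotten–Baumann sulfonylation in which each of the two phenoxides takes one tosyl group from its own equivalent of TsCl (any mixed anhydride at the acid is hydrolysed by the aqueous base); aryl tosylates are chosen because they survive AlCl3, cold aqueous KOH, N-bromosuccinimide and Bu3SnH.

Step 4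
Reactants: 8 3,4-bis(tosyloxy)benzoic acid; 9 phloroglucinol
Product: 11 [3,4-bis(tosyloxy)phenyl](2,4,6-trihydroxyphenyl)methanone, via acid chloride 10 (not isolated)
Conditions: (COCl)2, DMF (cat.), CH2Cl2, rt; then 9, AlCl3, PhNO2, 0 → 60 °C; aq. HCl
Reagents that add atoms: none
Why: Friedel–Crafts C-acylation of the very electron-rich phloroglucinol; the acylated ring is deactivated, so it reacts once.

Step 5
Reactants: 11 [3,4-bis(tosyloxy)phenyl](2,4,6-trihydroxyphenyl)methanone; 12 prenyl bromide, 1-bromo-3-methylbut-2-ene (2.1 equiv, one equivalent consumed per ring carbon)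
Product: 13 [3,4-bis(tosyloxy)phenyl][2,4,6-trihydroxy-3,5-bis(3-methylbut-2-en-1-yl)phenyl]methanone
Conditions: 12 (2.1 equiv), 10% aq. KOH, 0 °C
Reagents that add atoms: prenyl bromide (the second equivalent of 12), CC(C)=CCBr
Why: Twofold C-alkylation of the acylphloroglucinol polyanion in water, where solvation of oxygen steers the soft allylic bromide to the two free ring carbons (the standard route to 3,5-diprenyl acylphloroglucinols; moderate yield expected).

Step 6
Reactants: 13 [3,4-bis(tosyloxy)phenyl][2,4,6-trihydroxy-3,5-bis(3-methylbut-2-en-1-yl)phenyl]methanone; 5 (4E)-5,9-dimethyl-2-(propan-2-ylidene)deca-4,8-dien-1-ol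
Product: 14 [3,4-bis(tosyloxy)phenyl]{4-{[(4E)-5,9-dimethyl-2-(propan-2-ylidene)deca-4,8-dien-1-yl]oxy}-2,6-dihydroxy-3,5-bis(3-methylbut-2-en-1-yl)phenyl}methanone
Conditions: PPh3, DIAD, THF, 0 °C → rt
Reagents that add atoms: none
Why: Mitsunobu etherification takes the most acidic OH, the one para to the acyl group that is not hydrogen-bonded to the ketone, and the neutral conditions avoid C-alkylation.

Step 7
Reactants: 14 para-O-allyl ether
Product: 15 (6S)-2-[3,4-bis(tosyloxy)benzoyl]-3,5-dihydroxy-4,6-bis(3-methylbut-2-en-1-yl)-6-[(5E)-2,6,10-trimethyl-3-methylideneundeca-5,9-dien-2-yl]cyclohexa-2,4-dien-1-one (ring C6 = C1 of the target, S)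
Conditions: cinchonidine or cinchonine (1.1 equiv; the pseudo-enantiomer that gives 15), PhMe, 30 °C; then cold aq. citric acid
Reagents that add atoms: none
Why: Proposed new method: deprotonation of the vinylogous acid by the alkaloid makes the ring an electron-rich phenoxide whose carbons C1 and C5 attack the CMe2 terminus of the allyl ether in an anion-accelerated [3,3] shift near room temperature, and the hydrogen-bonded chiral ammonium ion pair differentiates the enantiotopic carbons so that C1 is formed as S, while the low temperature keeps the product from the onward Cope shift of the new group to C3 and from there to C5; the closest known reaction types are the anion-accelerated Claisen rearrangement and the chiral-cation-controlled desymmetrising alkylative dearomatisation of the same diprenyl acylphloroglucinol anions.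

Step 8
Reactants: 15 (S)-dienone
Product: 17 (1S,5S,7S)-3-[3,4-bis(tosyloxy)benzoyl]-7-[(2E)-3,7-dimethylocta-2,6-dien-1-yl]-4-hydroxy-8,8-dimethyl-1,5-bis(3-methylbut-2-en-1-yl)bicyclo[3.3.1]non-3-ene-2,9-dione, via bromide 16 (not isolated)
Conditions: N-bromosuccinimide, CH2Cl2, −78 °C; then Bu3SnH (slow addition), Et3B/air, PhMe, 0 °C → rt
Reagents that add atoms: none
Why: Bromination turns C5, normally the nucleophilic enol carbon, into an enolonium-type centre (tertiary α-bromo-β-dicarbonyl), and bromine abstraction gives the electrophilic 1,3-dicarbonyl radical that adds 6-endo to the unhindered, nucleophilic CH2 terminus C6 of the 1,1-disubstituted alkene (Bu3SnH-mediated cyclisation of an α-halo-1,3-dicarbonyl, endo mode favoured by the ketone inside the forming ring); C5 is set because the tether on C1 can only reach its own ring face (5S), and C7 because Bu3SnH delivers hydrogen to the tertiary C7 radical from the convex face away from ring B, which leaves the geranyl group endo, cis to the C2–C4 bridge (7S).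

Step 9
Reactants: 17 bicyclic bis-tosylate
Product: 18 CNP0182339.2, (1S,5S,7S)-3-(3,4-dihydroxybenzoyl)-7-[(2E)-3,7-dimethylocta-2,6-dien-1-yl]-4-hydroxy-8,8-dimethyl-1,5-bis(3-methylbut-2-en-1-yl)bicyclo[3.3.1]non-3-ene-2,9-dione
Conditions: LiOH, 1,4-dioxane/H2O (degassed, Ar), 80 °C; then 1 M HCl
Reagents that add atoms: none
Why: Hydroxide attacks sulfur of the two aryl sulfonates while the triketone is protected as its enolate; C1 and C5 are quaternary and C7 is not acidic, so no stereocentre can epimerise.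

## Compound list

1 | ethyl but-2-ynoate | CC#CC(=O)OCC | starting material
2 | geranyl bromide, (2E)-1-bromo-3,7-dimethylocta-2,6-diene | BrC/C=C(\C)CCC=C(C)C | starting material
3 | lithium [1-(ethoxycarbonyl)-2-methylprop-1-en-1-yl](methyl)cuprate | CCOC(=O)C([Cu-]C)=C(C)C.[Li+] | intermediate
4 | ethyl (4E)-5,9-dimethyl-2-(propan-2-ylidene)deca-4,8-dienoate | CCOC(=O)C(=C(C)C)C/C=C(\C)CCC=C(C)C | intermediate
5 | (4E)-5,9-dimethyl-2-(propan-2-ylidene)deca-4,8-dien-1-ol | OCC(=C(C)C)C/C=C(\C)CCC=C(C)C | intermediate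
6 | 3,4-dihydroxybenzoic acid | OC(=O)c1ccc(O)c(O)c1 | starting material
7 | 4-methylbenzenesulfonyl chloride | Cc1ccc(cc1)S(Cl)(=O)=O | starting material
8 | 3,4-bis(tosyloxy)benzoic acid | OC(=O)c1ccc(OS(=O)(=O)c2ccc(C)cc2)c(OS(=O)(=O)c2ccc(C)cc2)c1 | intermediate
9 | phloroglucinol, benzene-1,3,5-triol | Oc1cc(O)cc(O)c1 | starting material
10 | 3,4-bis(tosyloxy)benzoyl chloride | ClC(=O)c1ccc(OS(=O)(=O)c2ccc(C)cc2)c(OS(=O)(=O)c2ccc(C)cc2)c1 | intermediate
11 | [3,4-bis(tosyloxy)phenyl](2,4,6-trihydroxyphenyl)methanone | O=C(c1c(O)cc(O)cc1O)c1ccc(OS(=O)(=O)c2ccc(C)cc2)c(OS(=O)(=O)c2ccc(C)cc2)c1 | intermediate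
12 | prenyl bromide, 1-bromo-3-methylbut-2-ene | CC(C)=CCBr | starting material
13 | [3,4-bis(tosyloxy)phenyl][2,4,6-trihydroxy-3,5-bis(3-methylbut-2-en-1-yl)phenyl]methanone | O=C(c1c(O)c(CC=C(C)C)c(O)c(CC=C(C)C)c1O)c1ccc(OS(=O)(=O)c2ccc(C)cc2)c(OS(=O)(=O)c2ccc(C)cc2)c1 | intermediate
14 | para-O-allyl ether of 13 (ether oxygen on the carbon that becomes C9; allyl = (4E)-5,9-dimethyl-2-(propan-2-ylidene)deca-4,8-dien-1-yl) | O=C(c1c(O)c(CC=C(C)C)c(OCC(=C(C)C)C/C=C(\C)CCC=C(C)C)c(CC=C(C)C)c1O)c1ccc(OS(=O)(=O)c2ccc(C)cc2)c(OS(=O)(=O)c2ccc(C)cc2)c1 | intermediate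
15 | (6S)-2-[3,4-bis(tosyloxy)benzoyl]-3,5-dihydroxy-4,6-bis(3-methylbut-2-en-1-yl)-6-[(5E)-2,6,10-trimethyl-3-methylideneundeca-5,9-dien-2-yl]cyclohexa-2,4-dien-1-one (one enol tautomer drawn; quaternary carbon = C1, S) | O=C1C(C(=O)c2ccc(OS(=O)(=O)c3ccc(C)cc3)c(OS(=O)(=O)c3ccc(C)cc3)c2)=C(O)C(CC=C(C)C)=C(O)[C@]1(CC=C(C)C)C(C)(C)C(=C)C/C=C(\C)CCC=C(C)C | intermediate
16 | C5-bromide of 15: 2-[3,4-bis(tosyloxy)benzoyl]-4-bromo-3-hydroxy-4,6-bis(3-methylbut-2-en-1-yl)-6-[(5E)-2,6,10-trimethyl-3-methylideneundeca-5,9-dien-2-yl]cyclohex-2-ene-1,5-dione (quaternary carbon arranged in space as in 15; both epimers at the brominated carbon, lost in the next stage) | O=C1C(C(=O)c2ccc(OS(=O)(=O)c3ccc(C)cc3)c(OS(=O)(=O)c3ccc(C)cc3)c2)=C(O)C(Br)(CC=C(C)C)C(=O)[C@]1(CC=C(C)C)C(C)(C)C(=C)C/C=C(\C)CCC=C(C)C | intermediate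
17 | (1S,5S,7S)-3-[3,4-bis(tosyloxy)benzoyl]-7-[(2E)-3,7-dimethylocta-2,6-dien-1-yl]-4-hydroxy-8,8-dimethyl-1,5-bis(3-methylbut-2-en-1-yl)bicyclo[3.3.1]non-3-ene-2,9-dione (geranyl on C7 endo, cis to the C2–C4 bridge) | CC(C)=CCC/C(C)=C/C[C@H]1C[C@]2(CC=C(C)C)C(=O)[C@@](CC=C(C)C)(C(=O)C(C(=O)c3ccc(OS(=O)(=O)c4ccc(C)cc4)c(OS(=O)(=O)c4ccc(C)cc4)c3)=C2O)C1(C)C | intermediate
18 | CNP0182339.2, (1S,5S,7S)-3-(3,4-dihydroxybenzoyl)-7-[(2E)-3,7-dimethylocta-2,6-dien-1-yl]-4-hydroxy-8,8-dimethyl-1,5-bis(3-methylbut-2-en-1-yl)bicyclo[3.3.1]non-3-ene-2,9-dione | CC(C)=CCC/C(C)=C/C[C@H]1C[C@]2(CC=C(C)C)C(=O)[C@@](CC=C(C)C)(C(=O)C(C(=O)c3ccc(O)c(O)c3)=C2O)C1(C)C | target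

## Step count and risks

Total step count: 9 (steps 1–2 make the side chain, steps 3–9 are the main line).
Longest linear sequence: 7 steps (6 → 8 → 11 → 13 → 14 → 15 → 17 → 18).

The three steps most likely to fail:

**Step 8.** The C5 radical may instead close 5-exo onto the prenyl group on C1, may be reduced back to 15 before it cyclises, or hydrogen delivery may give some 7-exo epimer. The fallback sets out from 15 and comes back at 17, and closes ring A by enolate C-alkylation instead. Anti-Markovnikov hydration of the 1,1-disubstituted alkene (9-BBN-H in excess, THF, then NaBO3·4H2O; the trisubstituted alkenes are left) gives the primary alcohol (6S)-2-[3,4-bis(tosyloxy)benzoyl]-3,5-dihydroxy-6-[(5E)-3-(hydroxymethyl)-2,6,10-trimethylundeca-5,9-dien-2-yl]-4,6-bis(3-methylbut-2-en-1-yl)cyclohexa-2,4-dien-1-one F1. I2, PPh3 and imidazole convert it into the primary iodide, the 3-(iodomethyl) analogue F2. Cs2CO3 in DMF then closes ring A by intramolecular C-alkylation of the C5 enolate. C7 is not controlled in this variant, so 17 is separated from its 7-exo epimer by chromatography, and O-alkylation is the expected side reaction.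

**Step 7.** The asymmetric induction by the ion pair is unproven, and the [3,3] product can move on by further Cope shifts if it is warmed. The fallback sets out from 14 and comes back at 15. The rearrangement is run without chiral control under Lewis-acid catalysis (Eu(fod)3, fod = 6,6,7,7,8,8,8-heptafluoro-2,2-dimethyloctane-3,5-dionate, CHCl3, 45 °C) to give the racemic dienone F3. This is resolved classically as the 1-phenylethylammonium salt of 15 F4 by fractional crystallisation, using the amine of the handedness that crystallises with the wanted enantiomer. A cold citric acid wash liberates 15.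

**Step 1.** The mixed cuprate 3 may transfer methyl to 2 or attack 2 at the tertiary allyl terminus. The fallback sets out from 2 and comes back at 4. Commercial ethyl acetoacetate is alkylated with 2 (K2CO3, acetone, reflux) to the keto ester ethyl (4E)-2-acetyl-5,9-dimethyldeca-4,8-dienoate F5. NaH and ClP(O)(OEt)2 give the enol phosphate ethyl (4E)-2-[1-(diethoxyphosphoryloxy)ethylidene]-5,9-dimethyldeca-4,8-dienoate F6 (alkene geometry irrelevant). Me2CuLi (Et2O, −78 → −40 °C) replaces the phosphate by methyl through addition–elimination to give 4.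

## Further compounds

F1 | step 8 | (6S)-2-[3,4-bis(tosyloxy)benzoyl]-3,5-dihydroxy-6-[(5E)-3-(hydroxymethyl)-2,6,10-trimethylundeca-5,9-dien-2-yl]-4,6-bis(3-methylbut-2-en-1-yl)cyclohexa-2,4-dien-1-one (both epimers at the new CH) | O=C1C(C(=O)c2ccc(OS(=O)(=O)c3ccc(C)cc3)c(OS(=O)(=O)c3ccc(C)cc3)c2)=C(O)C(CC=C(C)C)=C(O)[C@]1(CC=C(C)C)C(C)(C)C(CO)C/C=C(\C)CCC=C(C)C
F2 | step 8 | (6S)-2-[3,4-bis(tosyloxy)benzoyl]-3,5-dihydroxy-6-[(5E)-3-(iodomethyl)-2,6,10-trimethylundeca-5,9-dien-2-yl]-4,6-bis(3-methylbut-2-en-1-yl)cyclohexa-2,4-dien-1-one (both epimers at the CH) | O=C1C(C(=O)c2ccc(OS(=O)(=O)c3ccc(C)cc3)c(OS(=O)(=O)c3ccc(C)cc3)c2)=C(O)C(CC=C(C)C)=C(O)[C@]1(CC=C(C)C)C(C)(C)C(CI)C/C=C(\C)CCC=C(C)C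
F3 | step 7 | racemic 2-[3,4-bis(tosyloxy)benzoyl]-3,5-dihydroxy-4,6-bis(3-methylbut-2-en-1-yl)-6-[(5E)-2,6,10-trimethyl-3-methylideneundeca-5,9-dien-2-yl]cyclohexa-2,4-dien-1-one | O=C1C(C(=O)c2ccc(OS(=O)(=O)c3ccc(C)cc3)c(OS(=O)(=O)c3ccc(C)cc3)c2)=C(O)C(CC=C(C)C)=C(O)C1(CC=C(C)C)C(C)(C)C(=C)C/C=C(\C)CCC=C(C)C
F4 | step 7 | 1-phenylethylammonium salt of 15 (hand of the amine not drawn) | CC([NH3+])c1ccccc1.O=C1C(C(=O)c2ccc(OS(=O)(=O)c3ccc(C)cc3)c(OS(=O)(=O)c3ccc(C)cc3)c2)=C([O-])C(CC=C(C)C)=C(O)[C@]1(CC=C(C)C)C(C)(C)C(=C)C/C=C(\C)CCC=C(C)C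
F5 | step 1 | ethyl (4E)-2-acetyl-5,9-dimethyldeca-4,8-dienoate (racemic) | CCOC(=O)C(C(C)=O)C/C=C(\C)CCC=C(C)C
F6 | step 1 | ethyl (4E)-2-[1-(diethoxyphosphoryloxy)ethylidene]-5,9-dimethyldeca-4,8-dienoate | CCOC(=O)C(C/C=C(\C)CCC=C(C)C)=C(C)OP(=O)(OCC)OCC
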